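**Retrosynthetic overview**

1. The target is a (2R,3S,4S)-7,8,3',4'-tetrahydroxyflavan-3-ol (upper unit, rings A, C, B; 2,3-trans, 3,4-trans) bonded from C4 to C8 of (+)-catechin (lower unit, rings D, F, E). The last operations are global O-debenzylation and, before it, conversion of a C2 methyl ketal into C2–H by ionic hydrogenation.
2. The strategy rests on this feature: in the upper unit O1–C8a–C4a–C4 is a latent ortho-quinone methide of ring A whose methide carbon C4 carries catechin C8, and C2–C3 is an enol ether at the oxidation level of a ketone. Cutting C3–C4 and O1–C2 (retro oxa-[4+2]) gives an ortho-hydroxybenzhydrol and a (Z)-α-methoxy-β-benzyloxystyrene.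
3. The benzhydrol comes from addition of 8-lithio-penta-O-benzylcatechin to a 2-O-allyl ring A salicylaldehyde, followed by deallylation under neutral conditions.
4. The enol ether comes from 3',4'-dihydroxyacetophenone by benzylation, hypervalent-iodine α-hydroxylation with ketalisation, O-benzylation and loss of methanol.
5. Rings A, B, D, E and F are bought (D, F, E intact from the chiral pool); ring C is the only ring formed, in the key step.

Key step: step 12

Stereochemistry planned for: upper unit 2R,3S,4S (the aryl groups at C2 and C4 cis to each other and trans to the 3-oxygen), lower unit (2R,3S) as in (+)-catechin.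

The phosphoric acid is used as the enantiomer that leaves the Re face of the methide carbon open; the sense of induction in step 12 is not assigned in advance.

**Route**

Step 1
Reactants: 1 (+)-catechin
Product: 2 5,7,3',4'-tetra-O-benzyl-(+)-catechin
Conditions: BnBr (4.4 equiv), K2CO3, DMF, 0 °C → rt
Reagents that add atoms: benzyl bromide, BrCc1ccccc1
Why: Williamson etherification in which carbonate deprotonates only the four phenols, so the secondary 3-OH stays free and the mild base leaves C2 and C3 untouched.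

Step 2
Reactants: 2 5,7,3',4'-tetra-O-benzyl-(+)-catechin
Product: 3 8-bromo-5,7,3',4'-tetra-O-benzyl-(+)-catechin
Conditions: NBS (1.0 equiv), CH2Cl2, −78 °C → rt
Reagents that add atoms: N-bromosuccinimide, O=C1CCC(=O)N1Br
Why: Electrophilic aromatic bromination of the phloroglucinol-type ring D, where C8 is the more reactive of the two free positions in the tetrabenzyl ether, a known regioselective monobromination.

Step 3
Reactants: 3 8-bromo-5,7,3',4'-tetra-O-benzyl-(+)-catechin
Product: 4 8-bromo-3,5,7,3',4'-penta-O-benzyl-(+)-catechin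
Conditions: NaH, BnBr, DMF, 0 °C → rt
Reagents that add atoms: benzyl bromide, BrCc1ccccc1
Why: Williamson etherification of the secondary alkoxide removes the last acidic proton before the lithiation, and the aryl bromide is inert to NaH.

Step 4
Reactants: 5 2,3,4-trihydroxybenzaldehyde
Product: 6 3,4-bis(benzyloxy)-2-hydroxybenzaldehyde
Conditions: BnBr (2.1 equiv), K2CO3, DMF, rt
Reagents that add atoms: benzyl bromide, BrCc1ccccc1
Why: Williamson etherification in which the 2-oxygen, hydrogen-bonded to and conjugated with the formyl group, is the least nucleophilic, so the 4- and 3-oxygens should be benzylated first.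

Step 5
Reactants: 6 3,4-bis(benzyloxy)-2-hydroxybenzaldehyde
Product: 7 2-(allyloxy)-3,4-bis(benzyloxy)benzaldehyde
Conditions: allyl bromide, K2CO3, DMF, 60 °C
Reagents that add atoms: allyl bromide, C=CCBr
Why: Williamson allylation of the remaining chelated phenol; allyl is inert to an aryllithium at −78 °C and is later removed by palladium under neutral conditions, leaving benzyl ethers and the acid-labile benzhydrol alone.

Step 6
Reactants: 4 8-bromo-3,5,7,3',4'-penta-O-benzyl-(+)-catechin; 7 2-(allyloxy)-3,4-bis(benzyloxy)benzaldehyde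
Product: 9 [2-(allyloxy)-3,4-bis(benzyloxy)phenyl](3,5,7,3',4'-penta-O-benzylcatechin-8-yl)methanol (both carbinol epimers), via 8-lithio-penta-O-benzylcatechin 8 (not isolated)
Conditions: n-BuLi (1.05 equiv), THF, −78 °C; then 7, −78 → −40 °C; aq. NH4Cl
Reagents that add atoms: none
Why: Bromine–lithium exchange followed by 1,2-addition of the aryllithium to the aldehyde, as known for 8-lithiated benzylated flavan-3-ols and carbonyl compounds; the carbinol centre forms as a mixture, which is of no consequence because it becomes trigonal in step 12.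

Step 7
Reactants: 9 [2-(allyloxy)-3,4-bis(benzyloxy)phenyl](3,5,7,3',4'-penta-O-benzylcatechin-8-yl)methanol
Product: 10 [3,4-bis(benzyloxy)-2-hydroxyphenyl](3,5,7,3',4'-penta-O-benzylcatechin-8-yl)methanol (both carbinol epimers)
Conditions: Pd(PPh3)4 (5 mol%), morpholine (5 equiv), THF, rt; chromatography on Et3N-deactivated silica, used promptly
Reagents that add atoms: none
Why: Tsuji–Trost-type deallylation in which zerovalent palladium ionises the aryl allyl ether and morpholine captures the π-allyl fragment, neutral conditions under which the easily ionised benzhydrol and all benzyl ethers persist.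

Step 8
Reactants: 11 1-(3,4-dihydroxyphenyl)ethan-1-one
Product: 12 1-[3,4-bis(benzyloxy)phenyl]ethan-1-one
Conditions: BnBr (2.2 equiv), K2CO3, DMF, 60 °C
Reagents that add atoms: benzyl bromide, BrCc1ccccc1
Why: Williamson etherification of the two phenols; the methyl ketone is not alkylated by carbonate.

Step 9
Reactants: 12 1-[3,4-bis(benzyloxy)phenyl]ethan-1-one
Product: 13 2-[3,4-bis(benzyloxy)phenyl]-2,2-dimethoxyethan-1-ol
Conditions: PhI(OAc)2 (1.1 equiv), KOH (3 equiv), MeOH/THF, 0 °C → rt
Reagents that add atoms: methanol, CO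
Why: Moriarty α-hydroxylation: the enolate is captured by the hypervalent iodine reagent, methoxide adds to the carbonyl, the alkoxide displaces iodobenzene to a methoxy epoxide and methoxide opens it, giving the α-hydroxy dimethyl ketal directly under basic conditions that benzyl ethers tolerate.

Step 10
Reactants: 13 2-[3,4-bis(benzyloxy)phenyl]-2,2-dimethoxyethan-1-ol
Product: 14 1,2-bis(benzyloxy)-4-[2-(benzyloxy)-1,1-dimethoxyethyl]benzene
Conditions: NaH, BnBr, THF/DMF, 0 °C → rt
Reagents that add atoms: benzyl bromide, BrCc1ccccc1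
Why: Williamson etherification of the primary alkoxide; the ketal is stable to base.

Step 11
Reactants: 14 1,2-bis(benzyloxy)-4-[2-(benzyloxy)-1,1-dimethoxyethyl]benzene
Product: 15 (Z)-2-benzyloxy-1-methoxy-1-[3,4-bis(benzyloxy)phenyl]ethene
Conditions: TMSOTf (1.2 equiv), i-Pr2NEt (1.5 equiv), CH2Cl2, −20 °C → rt; basic work-up, stored over K2CO3
Reagents that add atoms: none
Why: Silyl-triflate-mediated elimination of methanol from a ketal: TMSOTf ionises one methoxy group and the hindered amine removes a proton from the only α-carbon; the (Z) isomer is expected because it places the aryl group trans to the benzyloxy group and the two oxygens cis, the preferred arrangement of a 1,2-dialkoxyalkene.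

Step 12
Reactants: 10 [3,4-bis(benzyloxy)-2-hydroxyphenyl](3,5,7,3',4'-penta-O-benzylcatechin-8-yl)methanol; 15 (Z)-2-benzyloxy-1-methoxy-1-[3,4-bis(benzyloxy)phenyl]ethene
Product: 17 (2R,3S,4S)-3,7,8-tris(benzyloxy)-2-[3,4-bis(benzyloxy)phenyl]-2-methoxy-4-(3,5,7,3',4'-penta-O-benzylcatechin-8-yl)chromane (2-methoxy ketal of the deca-O-benzyl dimer; 3,4-trans), via ortho-quinone methide 16 (not isolated)
Conditions: 3,3'-bis(2,4,6-triisopropylphenyl)-1,1'-binaphthyl-2,2'-diyl hydrogen phosphate (10 mol%, enantiomer chosen for the 4S configuration), 15 (2.5 equiv), 4 Å MS, toluene, −20 °C → rt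
Reagents that add atoms: none
Why: The chiral phosphoric acid protonates the benzylic hydroxyl of 10 and water leaves, giving the ring A ortho-quinone methide 16 (stabilised by the donor-rich catechin aryl on the methide carbon), which stays hydrogen-bonded through its carbonyl oxygen to the chiral phosphate; the nucleophilic CH(OBn) carbon of 15 then bonds to the methide carbon (C3–C4) while the ring A oxygen bonds to the methoxy-bearing carbon (O1–C2), a strongly asynchronous inverse-electron-demand oxa-[4+2] cycloaddition. The closest known reaction type is the Brønsted-acid-catalysed, including chiral-phosphoric-acid-catalysed, [4+2] cycloaddition of ortho-quinone methides generated from ortho-hydroxybenzhydrols with enol ethers, enamides and styrenes to give 2-substituted 4-arylchromans. Ring C is closed in the [4+2] mode, the four-atom component being O1=C8a–C4a=C4 and the two-atom component C3=C2 (should the addition be stepwise, the second bond forms by 6-exo-trig attack of the phenol oxygen on the aryl- and methoxy-stabilised oxocarbenium ion). C4 is set by the phosphate, which must leave the Re face of the methide carbon open (4S); C3 is set relative to C4 by the exo placement of the benzyloxy group, that is ring B endo over the methide, which gives 3,4-trans (3S); C2 follows from suprafacial addition of the (Z)-alkene (OMe cis to 3-OBn) and is of no consequence because step 13 erases it. The step needs regioselectivity, secured because bonding through the CH(OBn) carbon leaves the charge on the carbon that carries both OMe and the para-benzyloxyphenyl ring, chemoselectivity, secured because the only free phenol and hence the only possible quinone methide lies in ring A, and facial selectivity, which has to come from the catalyst because the catechin stereocentres are remote from C4.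

Step 13
Reactants: 17 (2R,3S,4S)-2-methoxy ketal of the deca-O-benzyl dimer
Product: 19 (2R,3S,4S)-3,7,8-tris(benzyloxy)-2-[3,4-bis(benzyloxy)phenyl]-4-[(2R,3S)-3,5,7,3',4'-penta-O-benzylcatechin-8-yl]chromane (deca-O-benzyl dimer), via C2 oxocarbenium ion 18 (not isolated)
Conditions: Et3SiH (5 equiv), BF3·OEt2 (2 equiv), CH2Cl2, −78 → −30 °C
Reagents that add atoms: none
Why: Ionic hydrogenation of a ketal: BF3 ionises the anomeric methoxy group to the ring B-conjugated oxocarbenium ion 18, and the silane should add axially to the half-chair in which 3-OBn and the 4-aryl group are pseudo-equatorial, on the face opposite the bulky catechin unit at C4, so that H2 ends trans-diaxial to H3 and ring B equatorial (2R, 2,3-trans).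

Step 14
Reactants: 19 deca-O-benzyl dimer
Product: 20 CNP0231186.1, (2R,3S,4S)-2-(3,4-dihydroxyphenyl)-4-[(2R,3S)-2-(3,4-dihydroxyphenyl)-3,5,7-trihydroxychroman-8-yl]chromane-3,7,8-triol
Conditions: H2 (1 atm), Pd(OH)2/C, THF/MeOH/H2O, rt; filtration and lyophilisation under argon
Reagents that add atoms: none
Why: Hydrogenolysis of the ten O-benzyl ethers, the standard unmasking of benzylated proanthocyanidins, which under one atmosphere at room temperature should leave the C4–aryl and C2–O1 bonds and all five stereocentres untouched.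

**Compound list**

1 | (+)-catechin | O[C@H]1Cc2c(O)cc(O)cc2O[C@@H]1c1ccc(O)c(O)c1 | starting material
2 | 5,7,3',4'-tetra-O-benzyl-(+)-catechin | c1c(OCc9ccccc9)cc(OCc9ccccc9)c2c1O[C@H](c1ccc(OCc9ccccc9)c(OCc9ccccc9)c1)[C@@H](O)C2 | intermediate
3 | 8-bromo-5,7,3',4'-tetra-O-benzyl-(+)-catechin | Brc1c(OCc9ccccc9)cc(OCc9ccccc9)c2c1O[C@H](c1ccc(OCc9ccccc9)c(OCc9ccccc9)c1)[C@@H](O)C2 | intermediate
4 | 8-bromo-3,5,7,3',4'-penta-O-benzyl-(+)-catechin | Brc1c(OCc9ccccc9)cc(OCc9ccccc9)c2c1O[C@H](c1ccc(OCc9ccccc9)c(OCc9ccccc9)c1)[C@@H](OCc9ccccc9)C2 | intermediate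
5 | 2,3,4-trihydroxybenzaldehyde | O=Cc1ccc(O)c(O)c1O | starting material
6 | 3,4-bis(benzyloxy)-2-hydroxybenzaldehyde | O=Cc1ccc(OCc9ccccc9)c(OCc9ccccc9)c1O | intermediate
7 | 2-(allyloxy)-3,4-bis(benzyloxy)benzaldehyde | O=Cc1ccc(OCc9ccccc9)c(OCc9ccccc9)c1OCC=C | intermediate
8 | 8-lithio-3,5,7,3',4'-penta-O-benzylcatechin (formed in the flask) | [Li]c1c(OCc9ccccc9)cc(OCc9ccccc9)c2c1O[C@H](c1ccc(OCc9ccccc9)c(OCc9ccccc9)c1)[C@@H](OCc9ccccc9)C2 | intermediate
9 | [2-(allyloxy)-3,4-bis(benzyloxy)phenyl](3,5,7,3',4'-penta-O-benzylcatechin-8-yl)methanol, both carbinol epimers | C=CCOc1c(OCc9ccccc9)c(OCc9ccccc9)ccc1C(O)c1c(OCc9ccccc9)cc(OCc9ccccc9)c2c1O[C@H](c1ccc(OCc9ccccc9)c(OCc9ccccc9)c1)[C@@H](OCc9ccccc9)C2 | intermediate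
10 | [3,4-bis(benzyloxy)-2-hydroxyphenyl](3,5,7,3',4'-penta-O-benzylcatechin-8-yl)methanol, both carbinol epimers | Oc1c(OCc9ccccc9)c(OCc9ccccc9)ccc1C(O)c1c(OCc9ccccc9)cc(OCc9ccccc9)c2c1O[C@H](c1ccc(OCc9ccccc9)c(OCc9ccccc9)c1)[C@@H](OCc9ccccc9)C2 | intermediate
11 | 1-(3,4-dihydroxyphenyl)ethan-1-one (3',4'-dihydroxyacetophenone) | CC(=O)c1ccc(O)c(O)c1 | starting material
12 | 1-[3,4-bis(benzyloxy)phenyl]ethan-1-one | CC(=O)c1ccc(OCc9ccccc9)c(OCc9ccccc9)c1 | intermediate
13 | 2-[3,4-bis(benzyloxy)phenyl]-2,2-dimethoxyethan-1-ol | OCC(OC)(OC)c1ccc(OCc9ccccc9)c(OCc9ccccc9)c1 | intermediate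
14 | 1,2-bis(benzyloxy)-4-[2-(benzyloxy)-1,1-dimethoxyethyl]benzene | COC(COCc9ccccc9)(OC)c1ccc(OCc9ccccc9)c(OCc9ccccc9)c1 | intermediate
15 | (Z)-2-benzyloxy-1-methoxy-1-[3,4-bis(benzyloxy)phenyl]ethene | CO/C(=C\OCc9ccccc9)c1ccc(OCc9ccccc9)c(OCc9ccccc9)c1 | intermediate
16 | (E)-2,3-bis(benzyloxy)-6-[(3,5,7,3',4'-penta-O-benzylcatechin-8-yl)methylidene]cyclohexa-2,4-dien-1-one, ring A ortho-quinone methide (formed in the flask) | O=C1C(OCc9ccccc9)=C(OCc9ccccc9)C=C/C1=C\c1c(OCc9ccccc9)cc(OCc9ccccc9)c2c1O[C@H](c1ccc(OCc9ccccc9)c(OCc9ccccc9)c1)[C@@H](OCc9ccccc9)C2 | intermediate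
17 | (2R,3S,4S)-3,7,8-tris(benzyloxy)-2-[3,4-bis(benzyloxy)phenyl]-2-methoxy-4-(3,5,7,3',4'-penta-O-benzylcatechin-8-yl)chromane | O(Cc9ccccc9)c1ccc([C@@]2(OC)Oc3c(ccc(OCc9ccccc9)c3OCc9ccccc9)[C@@H](c3c(OCc9ccccc9)cc(OCc9ccccc9)c4c3O[C@H](c3ccc(OCc9ccccc9)c(OCc9ccccc9)c3)[C@@H](OCc9ccccc9)C4)[C@@H]2OCc9ccccc9)cc1OCc9ccccc9 | intermediate
18 | C2 oxocarbenium ion of the deca-O-benzyl dimer (formed in the flask) | O(Cc9ccccc9)c1ccc(C2=[O+]c3c(ccc(OCc9ccccc9)c3OCc9ccccc9)[C@@H](c3c(OCc9ccccc9)cc(OCc9ccccc9)c4c3O[C@H](c3ccc(OCc9ccccc9)c(OCc9ccccc9)c3)[C@@H](OCc9ccccc9)C4)[C@@H]2OCc9ccccc9)cc1OCc9ccccc9 | intermediate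
19 | (2R,3S,4S)-3,7,8-tris(benzyloxy)-2-[3,4-bis(benzyloxy)phenyl]-4-[(2R,3S)-3,5,7,3',4'-penta-O-benzylcatechin-8-yl]chromane (deca-O-benzyl dimer) | O(Cc9ccccc9)c1ccc([C@H]2Oc3c(ccc(OCc9ccccc9)c3OCc9ccccc9)[C@@H](c3c(OCc9ccccc9)cc(OCc9ccccc9)c4c3O[C@H](c3ccc(OCc9ccccc9)c(OCc9ccccc9)c3)[C@@H](OCc9ccccc9)C4)[C@@H]2OCc9ccccc9)cc1OCc9ccccc9 | intermediate
20 | CNP0231186.1, (2R,3S,4S)-2-(3,4-dihydroxyphenyl)-4-[(2R,3S)-2-(3,4-dihydroxyphenyl)-3,5,7-trihydroxychroman-8-yl]chromane-3,7,8-triol | Oc1ccc([C@H]2Oc3c(ccc(O)c3O)[C@@H](c3c(O)cc(O)c4c3O[C@H](c3ccc(O)c(O)c3)[C@@H](O)C4)[C@@H]2O)cc1O | target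

**Step count and risks**

Total step count: 14. Longest linear sequence: 8 steps (steps 1, 2, 3, 6, 7, 12, 13, 14).

Steps most likely to fail:

1. Step 12. The phosphate may fail to control the face of C4, because the aryl group on the methide carbon is bulky, twisted out of plane and itself chiral and may override the catalyst. The benzyloxy group may also add partly endo and give 3,4-cis material, and the enol ether may be lost to acid hydrolysis or the quinone methide to self-condensation. Fallback, from 10 back to 19, with enamine control and later introduction of ring B: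
   - 10 is treated with sodium p-toluenesulfinate in aqueous formic acid to give the sulfone 2,3-bis(benzyloxy)-6-[(4-methylphenyl)sulfonyl(3,5,7,3',4'-penta-O-benzylcatechin-8-yl)methyl]phenol F1.
   - With NaHCO3 in CH2Cl2 the sulfone releases the same quinone methide under basic conditions. It is intercepted by the enamine of benzyloxyacetaldehyde and 2-[diphenyl(trimethylsilyloxy)methyl]pyrrolidine (whichever antipode delivers the 3S,4S series) in a Michael addition and hemiacetalisation, giving the 3,4-trans lactol (3S,4S)-3,7,8-tris(benzyloxy)-4-(3,5,7,3',4'-penta-O-benzylcatechin-8-yl)chroman-2-ol F2.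
   - The open aldehyde form of the lactol is treated with excess 3,4-bis(benzyloxy)phenylmagnesium bromide F3 (from commercial 4-bromo-1,2-bis(benzyloxy)benzene and magnesium) to give the diol 1-[3,4-bis(benzyloxy)phenyl]-2-(benzyloxy)-3-[3,4-bis(benzyloxy)-2-hydroxyphenyl]-3-(3,5,7,3',4'-penta-O-benzylcatechin-8-yl)propan-1-ol F4 as C1 epimers.
   - Catalytic p-toluenesulfonic acid in CH2Cl2 ionises the para-benzyloxybenzylic alcohol and the ring A phenol closes ring C reversibly, which should converge on the all-equatorial 2,3-trans ether 19.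

2. Step 13. Hydride may be delivered to the other face of the oxocarbenium ion, anti to the 3-benzyloxy group through the half-chair with pseudo-axial substituents, giving the 2,3-cis ether. The ion may also lose H3 to a flav-2-ene and so scramble C3. Fallback, from 17 back to 19, setting C2 by C–O bond formation instead of hydride delivery:
   - 17 is hydrolysed with pyridinium p-toluenesulfonate in wet acetone to the hemiketal (3S,4S)-3,7,8-tris(benzyloxy)-2-[3,4-bis(benzyloxy)phenyl]-4-(3,5,7,3',4'-penta-O-benzylcatechin-8-yl)chroman-2-ol F5, which is in equilibrium with its ring-opened aryl ketone.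
   - NaBH4 in THF/MeOH reduces the ketone form to the diol F4 described above.
   - The same acid-mediated cycloetherification through the ring B-stabilised benzylic cation closes ring C to 19 under thermodynamic control.

3. Step 4. Benzylation may not discriminate cleanly between the 2- and 3-oxygens, giving mixtures of dibenzyl ethers and over-benzylation. Fallback, from 5 back to 6, replacing selective protection by selective deprotection:
   - 5 is benzylated exhaustively (BnBr 3.5 equiv, K2CO3, DMF, 60 °C) to 2,3,4-tris(benzyloxy)benzaldehyde F6.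
   - MgBr2·OEt2 in toluene/Et2O at reflux, chelated between the formyl oxygen and the ortho ether oxygen, cleaves only the benzyl ether ortho to the aldehyde and returns 6.

**Further compounds**

F1 | step 12 | 2,3-bis(benzyloxy)-6-[(4-methylphenyl)sulfonyl(3,5,7,3',4'-penta-O-benzylcatechin-8-yl)methyl]phenol | Oc1c(OCc9ccccc9)c(OCc9ccccc9)ccc1C(S(=O)(=O)c1ccc(C)cc1)c1c(OCc9ccccc9)cc(OCc9ccccc9)c2c1O[C@H](c1ccc(OCc9ccccc9)c(OCc9ccccc9)c1)[C@@H](OCc9ccccc9)C2
F2 | step 12 | (3S,4S)-3,7,8-tris(benzyloxy)-4-(3,5,7,3',4'-penta-O-benzylcatechin-8-yl)chroman-2-ol, both anomers | OC2Oc3c(ccc(OCc9ccccc9)c3OCc9ccccc9)[C@@H](c3c(OCc9ccccc9)cc(OCc9ccccc9)c4c3O[C@H](c3ccc(OCc9ccccc9)c(OCc9ccccc9)c3)[C@@H](OCc9ccccc9)C4)[C@@H]2OCc9ccccc9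
F3 | step 12 | 3,4-bis(benzyloxy)phenylmagnesium bromide | Br[Mg]c1ccc(OCc9ccccc9)c(OCc9ccccc9)c1
F4 | step 12 | 1-[3,4-bis(benzyloxy)phenyl]-2-(benzyloxy)-3-[3,4-bis(benzyloxy)-2-hydroxyphenyl]-3-(3,5,7,3',4'-penta-O-benzylcatechin-8-yl)propan-1-ol, C1 epimers, C2 and C3 as in 19 | O(Cc9ccccc9)c1ccc(C(O)[C@@H](OCc9ccccc9)[C@H](c3c(OCc9ccccc9)cc(OCc9ccccc9)c4c3O[C@H](c3ccc(OCc9ccccc9)c(OCc9ccccc9)c3)[C@@H](OCc9ccccc9)C4)c3ccc(OCc9ccccc9)c(OCc9ccccc9)c3O)cc1OCc9ccccc9
F5 | step 13 | (3S,4S)-3,7,8-tris(benzyloxy)-2-[3,4-bis(benzyloxy)phenyl]-4-(3,5,7,3',4'-penta-O-benzylcatechin-8-yl)chroman-2-ol, both anomers | O(Cc9ccccc9)c1ccc(C2(O)Oc3c(ccc(OCc9ccccc9)c3OCc9ccccc9)[C@@H](c3c(OCc9ccccc9)cc(OCc9ccccc9)c4c3O[C@H](c3ccc(OCc9ccccc9)c(OCc9ccccc9)c3)[C@@H](OCc9ccccc9)C4)[C@@H]2OCc9ccccc9)cc1OCc9ccccc9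
F6 | step 4 | 2,3,4-tris(benzyloxy)benzaldehyde | O=Cc1ccc(OCc9ccccc9)c(OCc9ccccc9)c1OCc9ccccc9
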